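## Retrosynthetic overview

1. Target 30 ⇐ N-Boc ketal macrocycle 29 by one acid treatment that removes the Boc group and the temporary dioxolane.
2. 29 ⇐ open-chain bis-amide 26 by closing the 20-membered ring at the CH2–CH2 bond between the acrylamide N–CH2 and the middle carbon of the N–CH2–CH2–CH2–N segment (reductive N-acyliminium/enecarbamate coupling). The enabling feature is this 1,3-diaminopropane segment of the spermidine bridge in the macrocycle: the amide nitrogen makes its CH2 a latent N-acyliminium carbon, and the amine nitrogen two carbons away makes the middle CH2 the β-carbon of an N-vinyl carbamate (a Mannich pattern).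
3. 26 ⇐ aryl bromide 18 + (Z)-iodoacrylamide 24 (borylation/Suzuki–Miyaura, Z retained); the Z-acrylamide on C9b comes from Still–Gennari olefination of the C9b aldehyde.
4. Tricyclic core ⇐ (R)-4-aryl-4-cyanocyclohexenone by phenol oxa-Michael addition (cis fusion); the quaternary centre comes from enantioselective deprotonation of the prochiral 4-aryl-4-cyanocyclohexanone, itself from an arylacetonitrile and two methyl acrylates (Michael/Michael/Dieckmann).
5. Ring order: cyclohexanone ring → dihydrofuran ring → (temporary dioxolane) → 20-membered ring; the benzene ring is bought.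

Key step: step 16

Remark 1: the target is taken exactly as written: cis-fused (4aR,9bS)-hexahydrodibenzofuran-3-one, two Z-alkenes, saturated ketone, free secondary amine.
Remark 2: the sense of induction in step 3 is assigned by analogy with 4-tert-butylcyclohexanone (aryl equatorial in place of tert-butyl, cyano axial in place of hydrogen); if it proves opposite, the (S,S)-amide is used instead.

## Route

Step 1
Reactants: 1 2-(5-bromo-2-methoxyphenyl)acetonitrile; 2 methyl acrylate (2.2 equiv)
Product: 4 methyl 5-(5-bromo-2-methoxyphenyl)-5-cyano-2-oxocyclohexane-1-carboxylate (racemic; keto/enol and diastereomer mixture), via pimelate diester 3 (not isolated)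
Conditions: KOtBu (3 equiv), THF, 0 °C → rt; aq. HCl quench
Reagents that add atoms: none
Why: The benzylic nitrile anion should add twice to methyl acrylate (double Michael addition) and the resulting pimelate should close by Dieckmann condensation in the same pot; no stereocontrol is needed because step 2 returns an achiral ketone.

Step 2
Reactants: 4 methyl 5-(5-bromo-2-methoxyphenyl)-5-cyano-2-oxocyclohexane-1-carboxylate
Product: 5 1-(5-bromo-2-methoxyphenyl)-4-oxocyclohexane-1-carbonitrile (achiral)
Conditions: LiCl (cat.), H2O (2 equiv), DMSO, 150 °C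
Reagents that add atoms: none
Why: Krapcho dealkoxycarbonylation of the β-keto ester should proceed under neutral conditions that leave the tertiary nitrile and the aryl bromide untouched.

Step 3
Reactants: 5 1-(5-bromo-2-methoxyphenyl)-4-oxocyclohexane-1-carbonitrile
Product: 6 (R)-1-(5-bromo-2-methoxyphenyl)-4-(trimethylsilyloxy)cyclohex-3-ene-1-carbonitrile
Conditions: (R,R)-bis(1-phenylethyl)amine hydrochloride, n-BuLi (2 equiv), THF, −78 °C; then TMSCl and 5, −100 °C (internal quench)
Reagents that add atoms: chlorotrimethylsilane, C[Si](C)(C)Cl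
Why: Enantioselective deprotonation with a chiral lithium amide (LiCl present, silyl chloride as internal quench) should remove one of the two enantiotopic axial α-protons of the conformationally locked ketone, so the quaternary carbon becomes a stereocentre under reagent control; recrystallisation of nitrile 10 is planned to raise the enantiomeric purity.

Step 4
Reactants: 6 (R)-1-(5-bromo-2-methoxyphenyl)-4-(trimethylsilyloxy)cyclohex-3-ene-1-carbonitrile
Product: 7 (R)-1-(5-bromo-2-methoxyphenyl)-4-oxocyclohex-2-ene-1-carbonitrile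
Conditions: Pd(OAc)2 (1.05 equiv), MeCN, rt
Reagents that add atoms: none
Why: Saegusa–Ito oxidation should place the enone double bond on the side chosen in step 3 without touching the quaternary centre; the ligand-free palladium metal that forms is not expected to insert into the electron-rich aryl bromide at room temperature.

Step 5
Reactants: 7 (R)-1-(5-bromo-2-methoxyphenyl)-4-oxocyclohex-2-ene-1-carbonitrile
Product: 9 (4aR,9bR)-8-bromo-3-oxo-1,2,3,4,4a,9b-hexahydrodibenzo[b,d]furan-9b-carbonitrile (cis-fused), via phenol enone 8 (not isolated)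
Conditions: BBr3, CH2Cl2, −78 → 0 °C; cold aq. NaHCO3; then Et3N (cat.), CH2Cl2, rt
Reagents that add atoms: none
Why: BBr3 should cleave the aryl methyl ether and the freed phenol should add to the enone β-carbon by 5-exo-trig oxa-Michael addition; only the cis ring fusion is geometrically accessible, so the quaternary carbon fixes the new C4a centre, and the buffered quench keeps the phenol from adding to the nitrile.

Step 6
Reactants: 9 (4aR,9bR)-8-bromo-3-oxo-1,2,3,4,4a,9b-hexahydrodibenzo[b,d]furan-9b-carbonitrile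
Product: 10 (4aR,9bR)-8-bromo-1,2,4,4a-tetrahydro-9bH-spiro[dibenzo[b,d]furan-3,2'-[1,3]dioxolane]-9b-carbonitrile
Conditions: 1,2-bis(trimethylsilyloxy)ethane, TMSOTf (cat.), CH2Cl2, −78 → −20 °C
Reagents that add atoms: 1,2-bis(trimethylsilyloxy)ethane, C[Si](C)(C)OCCO[Si](C)(C)C
Why: Ketalisation by silyl transfer under aprotic conditions should protect the ketone without the retro-oxa-Michael opening that hot protic acid could cause.

Step 7
Reactants: 10 (4aR,9bR)-8-bromo-1,2,4,4a-tetrahydro-9bH-spiro[dibenzo[b,d]furan-3,2'-[1,3]dioxolane]-9b-carbonitrile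
Product: 11 (4aR,9bS)-8-bromo-1,2,4,4a-tetrahydro-9bH-spiro[dibenzo[b,d]furan-3,2'-[1,3]dioxolane]-9b-carbaldehyde
Conditions: DIBAL-H (1.5 equiv), toluene/CH2Cl2, −78 → −20 °C; aq. Rochelle salt, then wet silica gel
Reagents that add atoms: water, O
Why: DIBAL-H should stop at the aluminium aldimine of the tertiary nitrile, which is hydrolysed to the aldehyde on work-up, while ketal and aryl bromide are inert.

Step 8
Reactants: 11 (4aR,9bS)-8-bromo-1,2,4,4a-tetrahydro-9bH-spiro[dibenzo[b,d]furan-3,2'-[1,3]dioxolane]-9b-carbaldehyde; 12 methyl 2-[bis(2,2,2-trifluoroethoxy)phosphoryl]acetate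
Product: 13 methyl (Z)-3-[(4aR,9bS)-8-bromo-1,2,4,4a-tetrahydro-9bH-spiro[dibenzo[b,d]furan-3,2'-[1,3]dioxolan]-9b-yl]prop-2-enoate
Conditions: KHMDS, 18-crown-6, THF, −78 → −40 °C
Reagents that add atoms: none
Why: Still–Gennari olefination should give the Z-enoate through fast, irreversible elimination from the kinetic adduct of the electron-poor phosphonate; the aldehyde has no α-hydrogen, so it can neither enolise nor lose the β-aryloxy group.

Step 9
Reactants: 13 methyl (Z)-3-[(4aR,9bS)-8-bromo-…-9b-yl]prop-2-enoate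
Product: 14 (Z)-3-[(4aR,9bS)-8-bromo-1,2,4,4a-tetrahydro-9bH-spiro[dibenzo[b,d]furan-3,2'-[1,3]dioxolan]-9b-yl]prop-2-enoic acid
Conditions: LiOH·H2O, THF/H2O, rt; then 1 M HCl to pH 4, 0 °C
Reagents that add atoms: lithium hydroxide, [Li+].[OH-]
Why: Saponification of the methyl ester should leave the Z-alkene, the ketal (brief exposure to pH 4 in the cold) and the aryl bromide unchanged.

Step 10
Reactants: 14 (Z)-3-[(4aR,9bS)-8-bromo-…-9b-yl]prop-2-enoic acid
Product: 15 (Z)-3-[(4aR,9bS)-8-bromo-1,2,4,4a-tetrahydro-9bH-spiro[dibenzo[b,d]furan-3,2'-[1,3]dioxolan]-9b-yl]prop-2-enamide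
Conditions: DIC, ammonium 1-hydroxybenzotriazolate, DMF, 0 °C → rt
Reagents that add atoms: ammonium 1-hydroxybenzotriazolate, [NH4+].[O-]n1nnc2ccccc12
Why: Carbodiimide amidation through the hydroxybenzotriazole ester should give the primary amide under mild, nearly neutral conditions that keep the Z geometry.

Step 11
Reactants: 15 (Z)-3-[(4aR,9bS)-8-bromo-…-9b-yl]prop-2-enamide; 16 paraformaldehyde (as formaldehyde)
Product: 18 (Z)-3-[(4aR,9bS)-8-bromo-1,2,4,4a-tetrahydro-9bH-spiro[dibenzo[b,d]furan-3,2'-[1,3]dioxolan]-9b-yl]-N-(methoxymethyl)prop-2-enamide, via N-hydroxymethyl amide 17 (not isolated)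
Conditions: 16, K2CO3 (cat.), THF, 40 °C; then MeOH, PPTS (cat.), rt
Reagents that add atoms: methanol, CO
Why: Base-catalysed N-hydroxymethylation of the primary amide followed by acid-catalysed exchange with methanol should give the N,O-acetal, an N-acyliminium precursor that is stable to the basic conditions of step 15; PPTS in methanol at room temperature should leave the dioxolane intact.

Step 12
Reactants: 19 tert-butyl N-vinylcarbamate; 20 N-(4-bromobutyl)phthalimide
Product: 21 tert-butyl N-[4-(1,3-dioxoisoindolin-2-yl)butyl]-N-vinylcarbamate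
Conditions: NaH, DMF, 0 °C → rt
Reagents that add atoms: none
Why: The sodium salt of the secondary enecarbamate should be alkylated at nitrogen by the primary bromide (SN2), as is usual for N-vinyl amides and carbamates.

Step 13
Reactants: 21 tert-butyl N-[4-(1,3-dioxoisoindolin-2-yl)butyl]-N-vinylcarbamate
Product: 22 tert-butyl N-(4-aminobutyl)-N-vinylcarbamate
Conditions: N2H4·H2O, EtOH, 50 °C
Reagents that add atoms: none
Why: Ing–Manske hydrazinolysis should free the primary amine under conditions that leave the acid-sensitive N-vinyl carbamate untouched.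

Step 14
Reactants: 22 tert-butyl N-(4-aminobutyl)-N-vinylcarbamate; 23 (Z)-3-iodoacrylic acid
Product: 24 tert-butyl N-{4-[(Z)-3-iodoprop-2-enamido]butyl}-N-vinylcarbamate
Conditions: DIC, HOBt (0.2 equiv), CH2Cl2, 0 °C
Reagents that add atoms: none
Why: Carbodiimide coupling should acylate the amine faster than the amine can add to the β-iodo carbon, and the cold, nearly neutral medium keeps both the Z-iodoalkene and the enecarbamate.

Step 15
Reactants: 18 N-(methoxymethyl) Z-acrylamide aryl bromide; 24 tert-butyl N-{4-[(Z)-3-iodoprop-2-enamido]butyl}-N-vinylcarbamate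
Product: 26 tert-butyl N-{4-[(Z)-3-{(4aR,9bS)-9b-[(Z)-3-(methoxymethylamino)-3-oxoprop-1-enyl]-1,2,4,4a-tetrahydro-9bH-spiro[dibenzo[b,d]furan-3,2'-[1,3]dioxolan]-8-yl}prop-2-enamido]butyl}-N-vinylcarbamate, via aryl pinacolboronate 25 (not isolated)
Conditions: B2pin2 (1.1 equiv), KOAc, Pd(dppf)Cl2 (cat.), dioxane, 85 °C; then 24, aq. K3PO4, 45 °C
Reagents that add atoms: none
Why: Miyaura borylation followed in the same pot by Suzuki–Miyaura coupling with the alkenyl iodide should give the Z-cinnamamide with retention at the alkenyl carbon; at 45 °C with the boronate present the N-vinyl carbamate is not expected to undergo Heck arylation.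

Step 16
Reactants: 26 open-chain bis-amide
Product: 29 N-Boc ethylene-ketal macrocycle (20-membered ring; 4aR,9bS; both alkenes Z), via N-acyliminium ion 27 (not isolated), via macrocyclic N-Boc iminium ion 28 (not isolated)
Conditions: BF3·OEt2 (5 equiv), Et3SiH (10 equiv), CH2Cl2, −40 → −15 °C, 26 added over 8 h (final 1 mM); Et3N/MeOH quench
Reagents that add atoms: none
Why: Proposed new method: BF3 should abstract methoxide from the N-(methoxymethyl)acrylamide to give N-acyliminium ion 27, whose methylene carbon is attacked by the β-carbon of the tethered N-vinyl carbamate to form the new CH2–CH2 bond and N-Boc iminium ion 28, which Et3SiH reduces irreversibly; the dihydro-1,3-oxazine from amide-oxygen capture of 28 and the enecarbamate from proton loss both return to 28 under the same conditions. The closest known reaction types are the α-amidoalkylation of tertiary enamides and enecarbamates by N-acyliminium ions (the acid-catalysed dimerisation of N-vinyl amides is the same bond formation) and the BF3/Et3SiH reduction of N-Boc iminium ions, and what is new is their use together to close a large ring. The 20-membered ring is closed in a 20-endo-trig mode with respect to the iminium C=N bond, and the dioxolane is only carried along. No stereocentre is formed, since the three carbons involved all end as CH2 groups, and the 4aR,9bS centres and both Z-alkenes are not touched. The step needs ring closure to win over oligomerisation, which slow addition to about 1 mM and the rigid cis-fused core holding both Z-acrylamide arms should secure, and carbon attack to win over oxygen or nitrogen attack, which is reversible while hydride capture is not. It also needs hydride transfer to the iminium ion and not to the ketal or to a protonated enecarbamate, which the low temperature, the absence of a proton source and the low standing concentration of 26 should secure.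

Step 17
Reactants: 29 N-Boc ethylene-ketal macrocycle
Product: 30 CNP0159470.1 (target)
Conditions: TFA/CH2Cl2/H2O (10:10:1), 0 °C → rt; aq. NaHCO3 work-up
Reagents that add atoms: water, O
Why: Aqueous acid should cleave the Boc carbamate and hydrolyse the dioxolane in one operation; a retro-oxa-Michael opening of the β-aryloxy ketone would leave the quaternary centre intact and can only re-close to the cis-fused ring, so neither stereocentre is at risk.

## Compound list

1 | 2-(5-bromo-2-methoxyphenyl)acetonitrile | N#CCc1cc(Br)ccc1OC | starting material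
2 | methyl acrylate | C=CC(=O)OC | starting material
3 | dimethyl 4-(5-bromo-2-methoxyphenyl)-4-cyanoheptanedioate | COC(=O)CCC(C#N)(CCC(=O)OC)c1cc(Br)ccc1OC | intermediate
4 | methyl 5-(5-bromo-2-methoxyphenyl)-5-cyano-2-oxocyclohexane-1-carboxylate (racemic mixture) | COC(=O)C1CC(C#N)(c2cc(Br)ccc2OC)CCC1=O | intermediate
5 | 1-(5-bromo-2-methoxyphenyl)-4-oxocyclohexane-1-carbonitrile | N#CC1(c2cc(Br)ccc2OC)CCC(=O)CC1 | intermediate
6 | (R)-1-(5-bromo-2-methoxyphenyl)-4-(trimethylsilyloxy)cyclohex-3-ene-1-carbonitrile | C[Si](C)(C)OC1=CC[C@@](C#N)(c2cc(Br)ccc2OC)CC1 | intermediate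
7 | (R)-1-(5-bromo-2-methoxyphenyl)-4-oxocyclohex-2-ene-1-carbonitrile | O=C1C=C[C@@](C#N)(c2cc(Br)ccc2OC)CC1 | intermediate
8 | (R)-1-(5-bromo-2-hydroxyphenyl)-4-oxocyclohex-2-ene-1-carbonitrile | O=C1C=C[C@@](C#N)(c2cc(Br)ccc2O)CC1 | intermediate
9 | (4aR,9bR)-8-bromo-3-oxo-1,2,3,4,4a,9b-hexahydrodibenzo[b,d]furan-9b-carbonitrile | O=C1CC[C@]2(C#N)c3cc(Br)ccc3O[C@@H]2C1 | intermediate
10 | (4aR,9bR)-8-bromo-1,2,4,4a-tetrahydro-9bH-spiro[dibenzo[b,d]furan-3,2'-[1,3]dioxolane]-9b-carbonitrile | C14(OCCO4)CC[C@]2(C#N)c3cc(Br)ccc3O[C@@H]2C1 | intermediate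
11 | (4aR,9bS)-8-bromo-1,2,4,4a-tetrahydro-9bH-spiro[dibenzo[b,d]furan-3,2'-[1,3]dioxolane]-9b-carbaldehyde | C14(OCCO4)CC[C@]2(C=O)c3cc(Br)ccc3O[C@@H]2C1 | intermediate
12 | methyl 2-[bis(2,2,2-trifluoroethoxy)phosphoryl]acetate | COC(=O)CP(=O)(OCC(F)(F)F)OCC(F)(F)F | starting material
13 | methyl (Z)-3-[(4aR,9bS)-8-bromo-spiroketal-9b-yl]prop-2-enoate | C14(OCCO4)CC[C@]2(/C=C\C(=O)OC)c3cc(Br)ccc3O[C@@H]2C1 | intermediate
14 | (Z)-3-[(4aR,9bS)-8-bromo-spiroketal-9b-yl]prop-2-enoic acid | C14(OCCO4)CC[C@]2(/C=C\C(=O)O)c3cc(Br)ccc3O[C@@H]2C1 | intermediate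
15 | (Z)-3-[(4aR,9bS)-8-bromo-spiroketal-9b-yl]prop-2-enamide | C14(OCCO4)CC[C@]2(/C=C\C(N)=O)c3cc(Br)ccc3O[C@@H]2C1 | intermediate
16 | paraformaldehyde (formaldehyde) | C=O | starting material
17 | (Z)-3-[(4aR,9bS)-8-bromo-spiroketal-9b-yl]-N-(hydroxymethyl)prop-2-enamide | C14(OCCO4)CC[C@]2(/C=C\C(=O)NCO)c3cc(Br)ccc3O[C@@H]2C1 | intermediate
18 | (Z)-3-[(4aR,9bS)-8-bromo-spiroketal-9b-yl]-N-(methoxymethyl)prop-2-enamide | C14(OCCO4)CC[C@]2(/C=C\C(=O)NCOC)c3cc(Br)ccc3O[C@@H]2C1 | intermediate
19 | tert-butyl N-vinylcarbamate | C=CNC(=O)OC(C)(C)C | starting material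
20 | N-(4-bromobutyl)phthalimide | O=C1c2ccccc2C(=O)N1CCCCBr | starting material
21 | tert-butyl N-[4-(1,3-dioxoisoindolin-2-yl)butyl]-N-vinylcarbamate | C=CN(CCCCN1C(=O)c2ccccc2C1=O)C(=O)OC(C)(C)C | intermediate
22 | tert-butyl N-(4-aminobutyl)-N-vinylcarbamate | C=CN(CCCCN)C(=O)OC(C)(C)C | intermediate
23 | (Z)-3-iodoacrylic acid | OC(=O)/C=C\I | starting material
24 | tert-butyl N-{4-[(Z)-3-iodoprop-2-enamido]butyl}-N-vinylcarbamate | C=CN(CCCCNC(=O)/C=C\I)C(=O)OC(C)(C)C | intermediate
25 | aryl pinacolboronate of 18 | C14(OCCO4)CC[C@]2(/C=C\C(=O)NCOC)c3cc(B5OC(C)(C)C(C)(C)O5)ccc3O[C@@H]2C1 | intermediate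
26 | open-chain bis-amide (N-methoxymethyl Z-acrylamide on C9b; Z-cinnamamide carrying the 4-[Boc(vinyl)amino]butyl chain on C8) | C14(OCCO4)CC[C@]2(/C=C\C(=O)NCOC)c3cc(/C=C\C(=O)NCCCCN(C=C)C(=O)OC(C)(C)C)ccc3O[C@@H]2C1 | intermediate
27 | N-acyliminium ion from 26 | C14(OCCO4)CC[C@]2(/C=C\C(=O)[NH+]=C)c3cc(/C=C\C(=O)NCCCCN(C=C)C(=O)OC(C)(C)C)ccc3O[C@@H]2C1 | intermediate
28 | macrocyclic N-Boc iminium ion | C15(OCCO5)CC[C@]23/C=C\C(=O)NCCC=[N+](C(=O)OC(C)(C)C)CCCCNC(=O)/C=C\c4ccc(c2c4)O[C@@H]3C1 | intermediate
29 | N-Boc ethylene-ketal macrocycle (4aR,9bS; Z,Z) | C15(OCCO5)CC[C@]23/C=C\C(=O)NCCCN(C(=O)OC(C)(C)C)CCCCNC(=O)/C=C\c4ccc(c2c4)O[C@@H]3C1 | intermediate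
30 | CNP0159470.1 | O=C1CC[C@]23/C=C\C(=O)NCCCNCCCCNC(=O)/C=C\c4ccc(c2c4)O[C@@H]3C1 | target

("spiroketal" in the names of 13–18 stands for 1,2,4,4a-tetrahydro-9bH-spiro[dibenzo[b,d]furan-3,2'-[1,3]dioxolane].)

## Summary and risks

Total step count: 17. Longest linear sequence: 14 steps (steps 1–11, 15, 16, 17).

Steps most likely to fail:

1. Step 16 (the step proposed as a new method). The N-acyliminium ion may be captured between molecules (oligomerisation), the enecarbamate may be protonated and then reduced to an N-ethyl carbamate, or the dioxolane may be opened reductively. The fallback uses macrolactamisation, sets out from 13 and comes back at 30.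
   - Acid 23 would be coupled (DIC, HOBt) with commercial N1,N4-bis-Boc-spermidine to the iodoacrylamide tert-butyl N-{3-[(tert-butoxycarbonyl)amino]propyl}-N-{4-[(Z)-3-iodoprop-2-enamido]butyl}carbamate F1.
   - Ester 13 would be borylated as in step 15 to its aryl pinacolboronate F2 (not isolated) and coupled with F1 to the open-chain ester F3.
   - LiOH should give the open-chain acid F4, and pentafluorophenol/DIC its pentafluorophenyl ester F5.
   - TFA/CH2Cl2/H2O would remove both Boc groups and the dioxolane to give the amino keto pentafluorophenyl ester F6.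
   - Slow addition of F6 to i-Pr2NEt in MeCN at 1 mM should close the same 20-membered ring by acylation of the primary amine, which reacts in preference to the secondary one, and give 30 directly.

2. Step 3. The chiral base may discriminate poorly between the enantiotopic α-methylene groups of this 4,4-disubstituted ketone, or the sense may be opposite. The fallback sets out from 5 and comes back at 7.
   - Ketone 5 would be dehydrogenated twice with IBX (DMSO, 80 °C) to the prochiral dienone 1-(5-bromo-2-methoxyphenyl)-4-oxocyclohexa-2,5-diene-1-carbonitrile F7.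
   - One of its two enantiotopic C=C bonds would then be reduced by an ene-reductase of the Old Yellow Enzyme family (NADPH recycled with glucose and glucose dehydrogenase, buffer/DMSO), the enzyme being selected for the (R)-enone 7.

3. Step 15. The boronate may protodeboronate, iodoacrylamide 24 may lose HI under base, or the Z-alkenes may isomerise on palladium. The fallback sets out from 18 and comes back at 26.
   - Bromide 18 would be formylated (Pd(OAc)2, di(1-adamantyl)-n-butylphosphine, CO/H2, TMEDA, toluene, 100 °C) to the aryl aldehyde F8.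
   - F8 would be olefinated with 12 (KHMDS, 18-crown-6, THF, −78 °C) to the methyl (Z)-cinnamate F9.
   - F9 would be hydrolysed (LiOH) to the (Z)-cinnamic acid F10, which would be coupled with amine 22 (DIC, HOBt) to give 26.

## Further compounds

F1 | step 16 | tert-butyl N-{3-[(tert-butoxycarbonyl)amino]propyl}-N-{4-[(Z)-3-iodoprop-2-enamido]butyl}carbamate | CC(C)(C)OC(=O)NCCCN(CCCCNC(=O)/C=C\I)C(=O)OC(C)(C)C
F2 | step 16 | aryl pinacolboronate of 13 | C14(OCCO4)CC[C@]2(/C=C\C(=O)OC)c3cc(B5OC(C)(C)C(C)(C)O5)ccc3O[C@@H]2C1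
F3 | step 16 | open-chain ester (methyl Z-enoate on C9b; Z-cinnamamide of N1,N4-bis-Boc-spermidine on C8) | C14(OCCO4)CC[C@]2(/C=C\C(=O)OC)c3cc(/C=C\C(=O)NCCCCN(CCCNC(=O)OC(C)(C)C)C(=O)OC(C)(C)C)ccc3O[C@@H]2C1
F4 | step 16 | open-chain acid from F3 | C14(OCCO4)CC[C@]2(/C=C\C(=O)O)c3cc(/C=C\C(=O)NCCCCN(CCCNC(=O)OC(C)(C)C)C(=O)OC(C)(C)C)ccc3O[C@@H]2C1
F5 | step 16 | pentafluorophenyl ester of F4 | C14(OCCO4)CC[C@]2(/C=C\C(=O)Oc5c(F)c(F)c(F)c(F)c5F)c3cc(/C=C\C(=O)NCCCCN(CCCNC(=O)OC(C)(C)C)C(=O)OC(C)(C)C)ccc3O[C@@H]2C1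
F6 | step 16 | amino keto pentafluorophenyl ester (free spermidine chain, free ketone) | O=C1CC[C@]2(/C=C\C(=O)Oc5c(F)c(F)c(F)c(F)c5F)c3cc(/C=C\C(=O)NCCCCNCCCN)ccc3O[C@@H]2C1
F7 | step 3 | 1-(5-bromo-2-methoxyphenyl)-4-oxocyclohexa-2,5-diene-1-carbonitrile | N#CC1(c2cc(Br)ccc2OC)C=CC(=O)C=C1
F8 | step 15 | (Z)-3-[(4aR,9bS)-8-formyl-spiroketal-9b-yl]-N-(methoxymethyl)prop-2-enamide | C14(OCCO4)CC[C@]2(/C=C\C(=O)NCOC)c3cc(C=O)ccc3O[C@@H]2C1
F9 | step 15 | methyl (Z)-3-{(4aR,9bS)-9b-[(Z)-3-(methoxymethylamino)-3-oxoprop-1-enyl]-spiroketal-8-yl}prop-2-enoate | C14(OCCO4)CC[C@]2(/C=C\C(=O)NCOC)c3cc(/C=C\C(=O)OC)ccc3O[C@@H]2C1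
F10 | step 15 | (Z)-3-{(4aR,9bS)-9b-[(Z)-3-(methoxymethylamino)-3-oxoprop-1-enyl]-spiroketal-8-yl}prop-2-enoic acid | C14(OCCO4)CC[C@]2(/C=C\C(=O)NCOC)c3cc(/C=C\C(=O)O)ccc3O[C@@H]2C1
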